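**Retrosynthetic overview**
1. Piplartine-dimer A ⇒ cut both lactam C3=C4 bonds at once (two-directional double RCM) ⇒ acyclic tetraene bis-imide, with an N-acryloyl-N-but-3-enyl unit on each cyclobutane carbonyl.
2. Tetraene bis-imide ⇒ cut two imide N–C(O) bonds ⇒ α-truxillic-type diacid + 2 × N-(but-3-enyl)acrylamide (from but-3-en-1-amine + acryloyl chloride).
3. Diacid ⇒ head-to-tail topochemical [2+2] ⇒ 2 × (E)-3,4,5-trimethoxycinnamic acid. This sets all four stereocentres.
4. Ring order: cyclobutane first, then the two dihydropyridinone rings together in the last operation.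

**Assumption:** the target SMILES encodes the α-truxillic (1α,2α,3β,4β) head-to-tail pattern, which has an inversion centre and is achiral, so "single enantiomer" is read as this one diastereomer and no asymmetric induction is needed.

**Step 1**
Reactants: 1 (E)-3,4,5-trimethoxycinnamic acid (two molecules)
Product: 2 (1α,2α,3β,4β)-2,4-bis(3,4,5-trimethoxyphenyl)cyclobutane-1,3-dicarboxylic acid (α-truxillic-type head-to-tail dimer; aryls mutually trans; carboxyls mutually trans; centrosymmetric)
Conditions: hν (medium-pressure Hg lamp, borosilicate filter, λ > 290 nm), ground crystals (from EtOH) as stirred slurry in n-hexane, 20 °C, 48 h; unreacted 1 washed out with Et2O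
Reagents that add atoms: none
Why: Topochemical solid-state [2+2] photocycloaddition (Schmidt-type α-packing): inversion-related molecules of the hydrogen-bonded acid stack antiparallel with their C=C bonds parallel and within the roughly 4 Å contact limit, so only the head-to-tail dimer can form, each E-alkene keeps its aryl and carboxyl trans, and the crystallographic inversion centre places the two aryls trans and the two carboxyls trans, which fixes all four stereocentres of the target in this single step.

**Step 2**
Reactants: 3 but-3-en-1-amine; 4 acryloyl chloride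
Product: 5 N-(but-3-en-1-yl)prop-2-enamide
Conditions: NaOH (aq), CH2Cl2, 0 °C, 1 h
Reagents that add atoms: none
Why: Schotten–Baumann N-acylation of a primary amine by an acid chloride, which at 0 °C in the two-phase system is far faster than hydrolysis or aza-Michael addition to the acrylamide, and which creates no stereocentre.

**Step 3**
Reactants: 2 α-truxillic-type diacid; 5 N-(but-3-en-1-yl)prop-2-enamide (2.2 equiv)
Product: 8 (1α,2α,3β,4β)-N1,N3-diacryloyl-N1,N3-di(but-3-en-1-yl)-2,4-bis(3,4,5-trimethoxyphenyl)cyclobutane-1,3-dicarboxamide (tetraene bis-imide), via bis(acid chloride) 6 (not isolated), via lithium amidate 7 (not isolated)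
Conditions: 2, (COCl)2 (3 equiv), DMF (cat.), CH2Cl2, 0 °C to rt, evaporate; separately 5, LiN(SiMe3)2 (2.1 equiv), THF, −78 °C; add 6 in THF, −78 °C, 1 h; aq NH4Cl at −78 °C
Reagents that add atoms: oxalyl chloride, O=C(Cl)C(=O)Cl (Cl of intermediate 6 only); LiN(SiMe3)2, [Li]N([Si](C)(C)C)[Si](C)(C)C (Li of intermediate 7 only)
Why: Vilsmeier-catalysed acid chloride formation followed by N-acylation of a preformed lithium amidate (imide synthesis, any O-acyl isoimide collapsing by a Mumm-type O-to-N acyl shift), run at −78 °C without free amine base and with the amide kept in slight excess over LiN(SiMe3)2 so that neither ketene formation nor enolisation can epimerise the cyclobutane C–H bonds next to the carbonyls, the trans-1,3 carboxyls being unable to form a cyclic anhydride, so the four stereocentres of 2 are carried over unchanged.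

**Step 4 (key step)**
Reactants: 8 tetraene bis-imide
Product: 9 piplartine-dimer A (1α,2α,3β,4β; both 5,6-dihydropyridin-2(1H)-one rings closed)
Conditions: second-generation Hoveyda–Grubbs catalyst RuCl2(SIMes)(=CH-C6H4-2-OiPr) (2 × 5 mol %), 1,4-benzoquinone (20 mol %), CH2Cl2 (2 mM), 40 °C, argon sparge, 12 h
Reagents that add atoms: none
Why: Two-directional double ring-closing metathesis (RCM): the phosphine-free ruthenium carbene loads on each unhindered butenyl terminus and closes onto the acryloyl group on the same nitrogen, the low C–N rotation barrier of an imide making the reactive rotamer available, six-ring closure outrunning the 13-membered cross-closure between arms that sit on opposite faces of the cyclobutane, loss of ethene and the inertness of the conjugated cyclic products making both closures irreversible, the ring size enforcing the Z alkene geometry, and the neutral conditions leaving the four stereocentres untouched.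

**Compound list**
1 | (E)-3,4,5-trimethoxycinnamic acid | COc1cc(/C=C/C(=O)O)cc(OC)c1OC | starting material
2 | (1α,2α,3β,4β)-2,4-bis(3,4,5-trimethoxyphenyl)cyclobutane-1,3-dicarboxylic acid | COc1cc([C@H]2[C@H](C(=O)O)[C@H](c3cc(OC)c(OC)c(OC)c3)[C@H]2C(=O)O)cc(OC)c1OC | intermediate
3 | but-3-en-1-amine | C=CCCN | starting material
4 | acryloyl chloride | C=CC(=O)Cl | starting material
5 | N-(but-3-en-1-yl)prop-2-enamide | C=CCCNC(=O)C=C | intermediate
6 | (1α,2α,3β,4β)-2,4-bis(3,4,5-trimethoxyphenyl)cyclobutane-1,3-dicarbonyl dichloride | COc1cc([C@H]2[C@H](C(=O)Cl)[C@H](c3cc(OC)c(OC)c(OC)c3)[C@H]2C(=O)Cl)cc(OC)c1OC | intermediate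
7 | lithium N-(but-3-en-1-yl)acrylamidate | [Li]N(CCC=C)C(=O)C=C | intermediate
8 | (1α,2α,3β,4β)-N1,N3-diacryloyl-N1,N3-di(but-3-en-1-yl)-2,4-bis(3,4,5-trimethoxyphenyl)cyclobutane-1,3-dicarboxamide | COc1cc([C@H]2[C@H](C(=O)N(CCC=C)C(=O)C=C)[C@H](c3cc(OC)c(OC)c(OC)c3)[C@H]2C(=O)N(CCC=C)C(=O)C=C)cc(OC)c1OC | intermediate
9 | piplartine-dimer A | COc1cc([C@H]2[C@H](C(=O)N3CCC=CC3=O)[C@H](c3cc(OC)c(OC)c(OC)c3)[C@H]2C(=O)N2CCC=CC2=O)cc(OC)c1OC | target

**Total step count:** 4. **Longest linear sequence:** 3 (1 → 2 → 8 → 9).

**Steps most likely to fail, each with a fallback**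

**Step 1.** The crystal form of 1 in hand may be photoinert, or conversion may stall as the lattice degrades.
- The fallback sets out from 1 and returns at 2. It moves stereocontrol from the crystal lattice of the free acid to a discrete Lewis-acid complex.
- Fischer esterification of 1 (MeOH, cat. H2SO4) gives methyl (E)-3,4,5-trimethoxycinnamate F1.
- SnCl4 (0.5 equiv, CH2Cl2) binds two ester carbonyls to give the 2:1 ester–SnCl4 complex F2. In this complex the cinnamate units lie antiparallel and the excited-state reactivity is raised.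
- Irradiation of F2 through a borosilicate filter, as crystals or in CH2Cl2, followed by aqueous work-up gives dimethyl (1α,2α,3β,4β)-2,4-bis(3,4,5-trimethoxyphenyl)cyclobutane-1,3-dicarboxylate F3.
- LiOH in THF/H2O at rt, then HCl, returns to 2.

**Step 3.** A hindered acid chloride meets a hindered secondary amidate that also carries a Michael acceptor. Possible outcomes are slow acylation, aza-Michael oligomers, or α-to-γ epimerisation.
- The fallback sets out from 2 (with 3 and 4) and returns at 8. It builds the imide in the reverse order.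
- 2 is coupled with the small primary amine 3 (EDC·HCl, HOBt, CH2Cl2) to give (1α,2α,3β,4β)-N1,N3-di(but-3-en-1-yl)-2,4-bis(3,4,5-trimethoxyphenyl)cyclobutane-1,3-dicarboxamide F4.
- LiN(SiMe3)2 (THF, −78 °C) converts F4 into its dilithium bis-amidate F5, whose ring C–H bonds are not acidic.
- F5 is acylated by the small electrophile 4 to give 8.

**Step 4.** The RCM may stop after one ring. Other failure modes are chelation of the ruthenium carbene by an imide carbonyl, alkene isomerisation, and oligomerisation.
- The fallback sets out from 5 (together with 6 made from 2 as in step 3) and returns at 9. It closes each ring before the coupling instead of after it.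
- RCM of 5 with the same catalyst in refluxing CH2Cl2 gives 5,6-dihydropyridin-2(1H)-one F6.
- LiN(SiMe3)2 (THF, −78 °C) gives its N-lithio derivative F7.
- Two equivalents of F7 are acylated by 6 at −78 °C to give 9 directly.

**Further compounds**
F1 | step 1 | methyl (E)-3,4,5-trimethoxycinnamate | COC(=O)/C=C/c1cc(OC)c(OC)c(OC)c1
F2 | step 1 | 2:1 complex of F1 and SnCl4 | COC(=O)/C=C/c1cc(OC)c(OC)c(OC)c1.COC(=O)/C=C/c1cc(OC)c(OC)c(OC)c1.Cl[Sn](Cl)(Cl)Cl
F3 | step 1 | dimethyl (1α,2α,3β,4β)-2,4-bis(3,4,5-trimethoxyphenyl)cyclobutane-1,3-dicarboxylate | COc1cc([C@H]2[C@H](C(=O)OC)[C@H](c3cc(OC)c(OC)c(OC)c3)[C@H]2C(=O)OC)cc(OC)c1OC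
F4 | step 3 | (1α,2α,3β,4β)-N1,N3-di(but-3-en-1-yl)-2,4-bis(3,4,5-trimethoxyphenyl)cyclobutane-1,3-dicarboxamide | COc1cc([C@H]2[C@H](C(=O)NCCC=C)[C@H](c3cc(OC)c(OC)c(OC)c3)[C@H]2C(=O)NCCC=C)cc(OC)c1OC
F5 | step 3 | dilithium bis-amidate of F4 | COc1cc([C@H]2[C@H](C(=O)N([Li])CCC=C)[C@H](c3cc(OC)c(OC)c(OC)c3)[C@H]2C(=O)N([Li])CCC=C)cc(OC)c1OC
F6 | step 4 | 5,6-dihydropyridin-2(1H)-one | O=C1C=CCCN1
F7 | step 4 | N-lithio-5,6-dihydropyridin-2(1H)-one | O=C1C=CCCN1[Li]
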